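**Retrosynthetic overview**

1. Endgame: the target comes from 27 by C15 methylenation, C13 acetylation and C8 desilylation; 27 comes from ketone 24 by erasing a temporary C11 carbonyl.
2. Key disconnection C12–C13: 24 comes from the open bromoketone–aldehyde 22 by a SmI2 Reformatsky-type aldol macrocyclisation. Enabling feature: C12(CH3)–C13(O) is a syn propionate-aldol pair whose carbonyl partner can sit on C11, one of the three function-free ring methylenes C9–C11, and the ring oxygen O14 of the cis-fused γ-lactone lies α to C13, so a samarium aldolate can chelate it.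
3. 22 comes from cross-metathesis at C6=C7 of lactone–epoxide 14 with bromohydrin 19; C8 is taken from (S)-linalool.
4. 14 comes from methylidene lactone 8 (L-glyceraldehyde acetonide, Ueno–Stork cyclisation) and vinyl iodide 11; hydroboration/Suzuki coupling sets C1, Shi epoxidation sets C3/C4.
5. Ring order: γ-lactone (steps 5–6), oxirane (step 9), 14-membered carbocycle (step 16).

Key step: step 16

Remark on numbering: cembrane numbering of the target is used throughout: C1 (ring-fusion CH), C2, C3/C4 (epoxide), C5, C6=C7, C8 (carbinol), C9–C11, C12 (CHCH3), C13 (CHOAc), C14 (lactone O–CH), C15/C16/C17 (lactone α-carbon, carbonyl, exocyclic CH2).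
Assumption: (S)-2,2-dimethyl-1,3-dioxolane-4-carbaldehyde and (S)-(+)-linalool are taken as commercial enantiopure materials; 19–22 are carried as epimer mixtures at C11/C12, which converge in step 16.

**Route**

Step 1
Reactants: 1 (S)-2,2-dimethyl-1,3-dioxolane-4-carbaldehyde
Product: 2 (R)-4-ethynyl-2,2-dimethyl-1,3-dioxolane
Conditions: Ohira–Bestmann reagent, K2CO3, MeOH, 0 °C to rt
Reagents that add atoms: dimethyl (1-diazo-2-oxopropyl)phosphonate, CC(=O)C(=[N+]=[N-])P(=O)(OC)OC
Why: The Ohira–Bestmann (Seyferth–Gilbert) homologation turns the aldehyde into the terminal alkyne under mild base, which should leave the oxygenated stereocentre (future C14) intact.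

Step 2
Reactants: 2 (R)-4-ethynyl-2,2-dimethyl-1,3-dioxolane
Product: 3 (R)-but-3-yne-1,2-diol
Conditions: 1 M HCl, THF/H2O, rt
Reagents that add atoms: none
Why: Acid-catalysed acetal hydrolysis should free the 1,2-diol without touching the alkyne or the stereocentre.

Step 3
Reactants: 3 (R)-but-3-yne-1,2-diol
Product: 5 (R)-1-[(4-methoxybenzyl)oxy]but-3-yn-2-ol, via dibutylstannylene acetal 4 (not isolated)
Conditions: Bu2SnO, toluene, reflux (−H2O); then PMBCl, Bu4NI, 90 °C
Reagents that add atoms: 4-methoxybenzyl chloride, COc1ccc(CCl)cc1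
Why: Stannylene-acetal activation should direct the O-alkylation to the primary oxygen (C13–O), leaving the propargylic hydroxyl (future O14) free.

Step 4
Reactants: 5 (R)-1-[(4-methoxybenzyl)oxy]but-3-yn-2-ol
Product: 6 (2R)-2-(2-bromo-1-ethoxyethoxy)-1-[(4-methoxybenzyl)oxy]but-3-yne (both acetal epimers)
Conditions: ethyl vinyl ether, NBS, CH2Cl2, −40 to 0 °C
Reagents that add atoms: ethyl vinyl ether, C=COCC; N-bromosuccinimide, O=C1CCC(=O)N1Br
Why: Bromoacetalisation of the enol ether by the alcohol should install C15–C16 as a mixed bromoacetal whose acetal centre is later destroyed.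

Step 5
Reactants: 6 (2R)-2-(2-bromo-1-ethoxyethoxy)-1-[(4-methoxybenzyl)oxy]but-3-yne
Product: 7 (5R)-2-ethoxy-5-{[(4-methoxybenzyl)oxy]methyl}-4-methylideneoxolane (both C2 epimers)
Conditions: Bu3SnH, AIBN (cat.), benzene, 80 °C, slow addition
Reagents that add atoms: none
Why: In this Ueno–Stork radical cyclisation the primary radical should close 5-exo-dig onto the alkyne, forming C1–C15 and the exocyclic C1=C2 methylene.

Step 6
Reactants: 7 (5R)-2-ethoxy-5-{[(4-methoxybenzyl)oxy]methyl}-4-methylideneoxolane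
Product: 8 (R)-5-{[(4-methoxybenzyl)oxy]methyl}-4-methylideneoxolan-2-one
Conditions: CrO3, H2SO4, H2O, acetone, 0 °C, short contact
Reagents that add atoms: water, O
Why: Jones oxidation should hydrolyse the cyclic acetal and oxidise the lactol to the γ-lactone in one operation without touching C14.

Step 7
Reactants: 9 pent-1-en-4-yne
Product: 11 (E)-1-iodo-2-methylpenta-1,4-diene, via alkenylalane 10 (not isolated)
Conditions: Me3Al, Cp2ZrCl2 (cat.), CH2Cl2, 0 °C to rt; then I2, THF, −30 °C
Reagents that add atoms: trimethylaluminium, C[Al](C)C; iodine, II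
Why: Zirconium-catalysed carboalumination (Negishi) adds methyl and aluminium syn with the metal at the terminus, and iodinolysis with retention should give the (E)-iodide.

Step 8
Reactants: 8 (R)-5-{[(4-methoxybenzyl)oxy]methyl}-4-methylideneoxolan-2-one; 11 (E)-1-iodo-2-methylpenta-1,4-diene
Product: 13 (4S,5R)-4-[(2E)-3-methylhexa-2,5-dien-1-yl]-5-{[(4-methoxybenzyl)oxy]methyl}oxolan-2-one, via B-alkyl-9-BBN adduct 12 (not isolated)
Conditions: 9-BBN (1.05 equiv), THF, 0 °C to rt; then 11, Pd(dppf)Cl2 (cat.), AsPh3, Cs2CO3, DMF/THF/H2O, rt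
Reagents that add atoms: none
Why: 9-BBN should add to the exocyclic alkene from the face anti to the neighbouring CH2OPMB group, which places C2 cis to C13 on the lactone (C1 set), and the B-alkyl Suzuki–Miyaura coupling forms C2–C3 with retention of the E geometry.

Step 9
Reactants: 13 (4S,5R)-4-[(2E)-3-methylhexa-2,5-dien-1-yl]-5-{[(4-methoxybenzyl)oxy]methyl}oxolan-2-one
Product: 14 (4S,5R)-4-{[(2R,3R)-3-methyl-3-(prop-2-en-1-yl)oxiran-2-yl]methyl}-5-{[(4-methoxybenzyl)oxy]methyl}oxolan-2-one
Conditions: 1,2:4,5-di-O-isopropylidene-β-D-erythro-2,3-hexodiulo-2,6-pyranose (cat.), Oxone, K2CO3, Bu4NHSO4, Na2B4O7/Na2EDTA buffer, MeCN/dimethoxymethane/H2O, 0 °C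
Reagents that add atoms: potassium peroxymonosulfate, [K+].[O-]S(=O)(=O)OO
Why: In the Shi epoxidation the chiral dioxirane should oxidise only the electron-rich trisubstituted alkene (the terminal vinyl is inert) through the spiro transition state that gives the (R,R)-epoxide from E-olefins with the D-fructose-derived ketone, setting C3 and C4 by reagent control.

Step 10
Reactants: 15 (S)-(+)-linalool
Product: 16 (3S)-3,7-dimethyl-3-(triethylsilyloxy)octa-1,6-diene
Conditions: TESOTf, 2,6-lutidine, CH2Cl2, −78 to 0 °C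
Reagents that add atoms: triethylsilyl trifluoromethanesulfonate, CC[Si](CC)(CC)OS(=O)(=O)C(F)(F)F
Why: A silyl triflate silylates the hindered tertiary alcohol (future C8–OH), which must be masked while C11 is a ketone.

Step 11
Reactants: 16 (3S)-3,7-dimethyl-3-(triethylsilyloxy)octa-1,6-diene
Product: 18 (4S)-4-methyl-4-(triethylsilyloxy)hex-5-enal, via secondary ozonide 17 (not isolated)
Conditions: O3, CH2Cl2, −78 °C (Sudan red 7B end point); then PPh3, −78 °C to rt
Reagents that add atoms: ozone, [O-][O+]=O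
Why: Ozonolysis should be chemoselective for the electron-rich trisubstituted alkene over the vinyl group, which is monosubstituted and flanked by the silyloxy quaternary carbon.

Step 12
Reactants: 18 (4S)-4-methyl-4-(triethylsilyloxy)hex-5-enal
Product: 19 (6S)-2-bromo-6-methyl-6-(triethylsilyloxy)oct-7-en-3-ol (epimers at C2 and C3)
Conditions: CH3CHBr2, n-BuLi, THF/Et2O/pentane, −110 °C; then 18; AcOH, −100 °C
Reagents that add atoms: 1,1-dibromoethane, CC(Br)Br
Why: Bromine–lithium exchange gives the 1-bromoethyl carbenoid, which adds to the aldehyde at very low temperature to deliver C12 and its methyl as a bromohydrin whose two new centres are later levelled.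

Step 13
Reactants: 14 (4S,5R)-4-{[(2R,3R)-3-methyl-3-(prop-2-en-1-yl)oxiran-2-yl]methyl}-5-{[(4-methoxybenzyl)oxy]methyl}oxolan-2-one; 19 (6S)-2-bromo-6-methyl-6-(triethylsilyloxy)oct-7-en-3-ol
Product: 20 (4S,5R)-4-({(2R,3R)-3-[(2E,4S)-8-bromo-7-hydroxy-4-methyl-4-(triethylsilyloxy)non-2-en-1-yl]-3-methyloxiran-2-yl}methyl)-5-{[(4-methoxybenzyl)oxy]methyl}oxolan-2-one
Conditions: second-generation Hoveyda–Grubbs catalyst (cat.), 19 (3 equiv), toluene, 45 °C, Ar purge
Reagents that add atoms: none
Why: Olefin cross-metathesis between the unhindered allyl group of 14 and the hindered vinyl group of 19 (which should not homodimerise) forms C6=C7, and the quaternary C8 next to the new alkene should enforce E geometry.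

Step 14
Reactants: 20 (the cross-metathesis product)
Product: 21 (4S,5R)-4-({(2R,3R)-3-[(2E,4S)-8-bromo-7-hydroxy-4-methyl-4-(triethylsilyloxy)non-2-en-1-yl]-3-methyloxiran-2-yl}methyl)-5-(hydroxymethyl)oxolan-2-one
Conditions: DDQ, CH2Cl2/pH 7 buffer, 0 °C
Reagents that add atoms: none
Why: Oxidative PMB cleavage under buffered conditions should free C13–OH while the epoxide, the silyl ether and the bromohydrin survive.

Step 15
Reactants: 21 (the diol)
Product: 22 (2R,3S)-3-({(2R,3R)-3-[(2E,4S)-8-bromo-4-methyl-7-oxo-4-(triethylsilyloxy)non-2-en-1-yl]-3-methyloxiran-2-yl}methyl)-5-oxooxolane-2-carbaldehyde (epimers at CHBr)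
Conditions: Dess–Martin periodinane, pyridine, CH2Cl2, 0 °C to rt; used crude
Reagents that add atoms: none
Why: Dess–Martin oxidation should convert the primary alcohol into the C13 aldehyde and the bromohydrin into the C11 α-bromo ketone in one operation, and the buffered neutral medium should not epimerise C14.

Step 16
Reactants: 22 (the bromoketone–aldehyde)
Product: 24 macrocyclic aldol: 14-membered carbocycle cis-fused at C1/C14 to the γ-lactone, 3,4-epoxide, (6E)-alkene, 8-OTES, 11-ketone, 12-methyl, 13-hydroxyl (C12/C13 syn and configured as in the target), via trivalent samarium enolate 23 (not isolated)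
Conditions: SmI2 (0.1 M in THF, 2.2 equiv) added over 2 h to 22 (0.002 M in THF), −78 °C; then sat. NH4Cl
Reagents that add atoms: none
Why: Two one-electron transfers from SmI2 cleave the C12–Br bond much faster than the aldehyde is reduced and give the trivalent samarium (Z)-enolate 23, which adds to the C13 aldehyde through a chair Zimmerman–Traxler array (Reformatsky-type aldol). The closest known reaction type is the SmI2-promoted intramolecular Reformatsky cyclisation of α-halo carbonyl compounds onto aldehydes, established for medium and large rings at high dilution. The 14-membered carbocycle closes in a 14-(enolendo)-exo-trig mode and no other ring is formed. C12 and C13 should come out syn from the Z-enolate with the aldehyde substituent equatorial, and their absolute sense should follow from five-membered chelation of samarium by the aldehyde oxygen and the lactone ring oxygen O14, with attack on the aldehyde face anti to C1 (Cram-chelate, 13,14-syn). The step needs regioselective enolate formation, which the position of the bromine fixes at C12, and survival of the α-acyloxy aldehyde, epoxide and lactone, which slow addition of SmI2 (never in excess) at −78 °C should secure. Cyclisation over oligomerisation is secured by the high dilution.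

Step 17
Reactants: 24 (the macrocyclic aldol)
Product: 25 C11 tosylhydrazone of 24
Conditions: TsNHNH2, THF, 40 °C
Reagents that add atoms: 4-methylbenzenesulfonohydrazide, Cc1ccc(S(=O)(=O)NN)cc1
Why: Condensation of the ketone with the sulfonyl hydrazide without added acid or base should avoid retro-aldol cleavage and epimerisation at C12.

Step 18
Reactants: 25 (the tosylhydrazone)
Product: 27 11-deoxo macrocycle (C11 = CH2; 13-hydroxyl, 8-OTES, saturated lactone α-carbon), via alkyldiazene 26 (not isolated)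
Conditions: catecholborane, CHCl3, 0 °C; then NaOAc·3H2O, 60 °C
Reagents that add atoms: none
Why: Hydride reduction of the tosylhydrazone C=N, acetate-induced loss of sulfinate and extrusion of N2 from the diazene (Caglioti-type reduction) should remove the temporary C11 carbonyl without touching the alkene, epoxide or lactone.

Step 19
Reactants: 27 (the 11-deoxo macrocycle)
Product: 30 α-methylene lactone with free 13-hydroxyl and 8-OTES, via Mannich base 28 (not isolated), via trimethylammonium iodide 29 (not isolated)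
Conditions: LDA (2.5 equiv), THF, −78 °C; Me2N=CH2 I, −78 °C to rt; then MeI, MeOH, rt; then NaHCO3, CH2Cl2/H2O, rt
Reagents that add atoms: N,N-dimethylmethyleneiminium iodide (Eschenmoser's salt), C=[N+](C)C.[I-]
Why: The lactone enolate (formed beside the C13 alkoxide) undergoes a Mannich reaction at C15, and quaternisation followed by β-elimination of trimethylamine gives the exocyclic C15=C17 alkene (Eschenmoser methylenation).

Step 20
Reactants: 30 (the α-methylene lactone alcohol)
Product: 31 8-O-triethylsilyl ether of the target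
Conditions: Ac2O, pyridine, DMAP (cat.), CH2Cl2, 0 °C
Reagents that add atoms: acetic anhydride, CC(=O)OC(C)=O
Why: DMAP-catalysed acylation esterifies the only free (secondary) hydroxyl at C13 with retention.

Step 21
Reactants: 31 (the silyl ether)
Product: 32 CNP0202356.4, (1S,3R,4R,6E,8S,12S,13R,14R)-13-acetoxy-3,4-epoxy-8-hydroxycembra-6,15(17)-dien-16,14-olide
Conditions: HF·pyridine, pyridine, THF, 0 °C
Reagents that add atoms: none
Why: Buffered fluoride desilylation should free the tertiary C8 alcohol while the trisubstituted epoxide, acetate and α-methylene lactone remain.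

**Compound list**

1 | (S)-2,2-dimethyl-1,3-dioxolane-4-carbaldehyde | O=C[C@@H]1COC(C)(C)O1 | starting material
2 | (R)-4-ethynyl-2,2-dimethyl-1,3-dioxolane | C#C[C@@H]1COC(C)(C)O1 | intermediate
3 | (R)-but-3-yne-1,2-diol | C#C[C@@H](O)CO | intermediate
4 | (R)-2,2-dibutyl-4-ethynyl-1,3,2-dioxastannolane | C#C[C@@H]1CO[Sn](CCCC)(CCCC)O1 | intermediate
5 | (R)-1-[(4-methoxybenzyl)oxy]but-3-yn-2-ol | C#C[C@@H](O)COCc1ccc(OC)cc1 | intermediate
6 | (2R)-2-(2-bromo-1-ethoxyethoxy)-1-[(4-methoxybenzyl)oxy]but-3-yne | C#C[C@@H](OC(CBr)OCC)COCc1ccc(OC)cc1 | intermediate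
7 | (5R)-2-ethoxy-5-{[(4-methoxybenzyl)oxy]methyl}-4-methylideneoxolane | CCOC1CC(=C)[C@H](COCc2ccc(OC)cc2)O1 | intermediate
8 | (R)-5-{[(4-methoxybenzyl)oxy]methyl}-4-methylideneoxolan-2-one | O=C1CC(=C)[C@H](COCc2ccc(OC)cc2)O1 | intermediate
9 | pent-1-en-4-yne | C#CCC=C | starting material
10 | (E)-dimethyl(2-methylpenta-1,4-dien-1-yl)alane | C[Al](C)/C=C(\C)CC=C | intermediate
11 | (E)-1-iodo-2-methylpenta-1,4-diene | I/C=C(\C)CC=C | intermediate
12 | (4S,5R)-4-[(9-borabicyclo[3.3.1]nonan-9-yl)methyl]-5-{[(4-methoxybenzyl)oxy]methyl}oxolan-2-one | O=C1C[C@H](CB2C3CCCC2CCC3)[C@H](COCc4ccc(OC)cc4)O1 | intermediate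
13 | (4S,5R)-4-[(2E)-3-methylhexa-2,5-dien-1-yl]-5-{[(4-methoxybenzyl)oxy]methyl}oxolan-2-one | O=C1C[C@H](C/C=C(\C)CC=C)[C@H](COCc2ccc(OC)cc2)O1 | intermediate
14 | (4S,5R)-4-{[(2R,3R)-3-methyl-3-(prop-2-en-1-yl)oxiran-2-yl]methyl}-5-{[(4-methoxybenzyl)oxy]methyl}oxolan-2-one | O=C1C[C@H](C[C@H]3O[C@]3(C)CC=C)[C@H](COCc2ccc(OC)cc2)O1 | intermediate
15 | (S)-(+)-linalool, (3S)-3,7-dimethylocta-1,6-dien-3-ol | C=C[C@@](C)(O)CCC=C(C)C | starting material
16 | (3S)-3,7-dimethyl-3-(triethylsilyloxy)octa-1,6-diene | C=C[C@@](C)(O[Si](CC)(CC)CC)CCC=C(C)C | intermediate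
17 | secondary ozonide (1,2,4-trioxolane) of the 6,7-alkene of 16 | C=C[C@@](C)(O[Si](CC)(CC)CC)CCC1OOC(C)(C)O1 | intermediate
18 | (4S)-4-methyl-4-(triethylsilyloxy)hex-5-enal | C=C[C@@](C)(O[Si](CC)(CC)CC)CCC=O | intermediate
19 | (6S)-2-bromo-6-methyl-6-(triethylsilyloxy)oct-7-en-3-ol | C=C[C@@](C)(O[Si](CC)(CC)CC)CCC(O)C(C)Br | intermediate
20 | (4S,5R)-4-({(2R,3R)-3-[(2E,4S)-8-bromo-7-hydroxy-4-methyl-4-(triethylsilyloxy)non-2-en-1-yl]-3-methyloxiran-2-yl}methyl)-5-{[(4-methoxybenzyl)oxy]methyl}oxolan-2-one | O=C1C[C@H](C[C@H]3O[C@]3(C)C/C=C/[C@@](C)(O[Si](CC)(CC)CC)CCC(O)C(C)Br)[C@H](COCc2ccc(OC)cc2)O1 | intermediate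
21 | 5-(hydroxymethyl) analogue of 20 (PMB removed) | O=C1C[C@H](C[C@H]3O[C@]3(C)C/C=C/[C@@](C)(O[Si](CC)(CC)CC)CCC(O)C(C)Br)[C@H](CO)O1 | intermediate
22 | (2R,3S)-3-({(2R,3R)-3-[(2E,4S)-8-bromo-4-methyl-7-oxo-4-(triethylsilyloxy)non-2-en-1-yl]-3-methyloxiran-2-yl}methyl)-5-oxooxolane-2-carbaldehyde | O=C1C[C@H](C[C@H]3O[C@]3(C)C/C=C/[C@@](C)(O[Si](CC)(CC)CC)CCC(=O)C(C)Br)[C@H](C=O)O1 | intermediate
23 | trivalent samarium (Z)-enolate of 22 (C11–O–SmI2, C11=C12) | O=C1C[C@H](C[C@H]3O[C@]3(C)C/C=C/[C@@](C)(O[Si](CC)(CC)CC)CC/C(O[Sm](I)I)=C/C)[C@H](C=O)O1 | intermediate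
24 | macrocyclic aldol: 11-oxo-13-hydroxy-8-(triethylsilyloxy)-3,4-epoxy-(6E)-ene 14-membered ring, cis-fused saturated γ-lactone (1S,3R,4R,8S,13R,14R; C12 as in the target) | C1C(=O)O[C@H]2[C@H](O)[C@@H](C)C(=O)CC[C@](C)(O[Si](CC)(CC)CC)/C=C/C[C@@]3(C)O[C@@H]3C[C@@H]12 | intermediate
25 | C11 tosylhydrazone of 24 | C1C(=O)O[C@H]2[C@H](O)[C@@H](C)C(=NNS(=O)(=O)c4ccc(C)cc4)CC[C@](C)(O[Si](CC)(CC)CC)/C=C/C[C@@]3(C)O[C@@H]3C[C@@H]12 | intermediate
26 | C11 alkyldiazene from 25 | C1C(=O)O[C@H]2[C@H](O)[C@@H](C)C(N=N)CC[C@](C)(O[Si](CC)(CC)CC)/C=C/C[C@@]3(C)O[C@@H]3C[C@@H]12 | intermediate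
27 | 11-deoxo macrocycle: 13-hydroxy-8-(triethylsilyloxy), saturated lactone α-carbon (1S,3R,4R,8S,12S,13R,14R) | C1C(=O)O[C@H]2[C@H](O)[C@@H](C)CCC[C@](C)(O[Si](CC)(CC)CC)/C=C/C[C@@]3(C)O[C@@H]3C[C@@H]12 | intermediate
28 | C15 (dimethylamino)methyl lactone (Mannich base of 27) | CN(C)CC1C(=O)O[C@H]2[C@H](O)[C@@H](C)CCC[C@](C)(O[Si](CC)(CC)CC)/C=C/C[C@@]3(C)O[C@@H]3C[C@@H]12 | intermediate
29 | C15 (trimethylammonio)methyl lactone iodide | C[N+](C)(C)CC1C(=O)O[C@H]2[C@H](O)[C@@H](C)CCC[C@](C)(O[Si](CC)(CC)CC)/C=C/C[C@@]3(C)O[C@@H]3C[C@@H]12.[I-] | intermediate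
30 | 13-deacetyl-8-O-triethylsilyl target (α-methylene lactone, free 13-OH) | C=C1C(=O)O[C@H]2[C@H](O)[C@@H](C)CCC[C@](C)(O[Si](CC)(CC)CC)/C=C/C[C@@]3(C)O[C@@H]3C[C@@H]12 | intermediate
31 | 8-O-triethylsilyl target | C=C1C(=O)O[C@H]2[C@H](OC(C)=O)[C@@H](C)CCC[C@](C)(O[Si](CC)(CC)CC)/C=C/C[C@@]3(C)O[C@@H]3C[C@@H]12 | intermediate
32 | CNP0202356.4, (1S,3R,4R,6E,8S,12S,13R,14R)-13-acetoxy-3,4-epoxy-8-hydroxycembra-6,15(17)-dien-16,14-olide | C=C1C(=O)O[C@H]2[C@H](OC(C)=O)[C@@H](C)CCC[C@](C)(O)/C=C/C[C@@]3(C)O[C@@H]3C[C@@H]12 | target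

**Step count and risks**

Total step count: 21. Longest linear sequence: 17 (steps 1–6, 8, 9, 13–21).

Most likely to fail:

1. Step 16. What may go wrong: oligomerisation or simple reductive debromination (protonation of the enolate) instead of ring closure, or attack on the wrong aldehyde face. Fallback, setting out from 14 and 19 and coming back at 24: the C12–C13 bond would be made in the open chain and the ring closed at C6=C7 instead. DDQ cleavage of the PMB ether of 14 would give the lactone alcohol F1, and Dess–Martin oxidation the lactone aldehyde F2. Dess–Martin oxidation of 19 would give the α-bromo ketone F3. An intermolecular SmI2 Reformatsky coupling of F3 with an excess of F2 at −78 °C would give the open-chain aldol diene F4, whose diastereomers can be separated at this stage. Ring-closing metathesis of F4 with the second-generation Grubbs catalyst at high dilution would then give 24.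

2. Step 13. What may go wrong: slow turnover at the hindered silyloxy-substituted vinyl group, with 14 consumed by homodimerisation. Fallback, setting out from 15 and 14 and coming back at 20: the metathesis would be run on the free tertiary allylic alcohol and C12 added afterwards. Selective ozonolysis of 15 with NaBH4 work-up would give (S)-4-methylhex-5-ene-1,4-diol F5. Cross-metathesis of F5 with 14 (free allylic hydroxyl, far more reactive) would give the diol F6. TESCl/imidazole/DMAP would give the bis-silyl ether F7. Swern oxidation, which oxidises a primary triethylsilyl ether directly, would give the aldehyde F8. Addition of 1-bromo-1-lithioethane at −110 °C, as in step 12, would give 20.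

3. Step 18. What may go wrong: retro-aldol cleavage or C12 epimerisation on the way to the hydrazone, or opening of the epoxide by the borane. Fallback, setting out from 24 and coming back at 27: the carbonyl would be removed by radical deoxygenation. Evans–Tishchenko reduction of 24 (SmI2 cat., acetaldehyde, THF, −10 °C) would give the anti 11-hydroxy 13-acetate F9, which differentiates the two oxygens. 1,1'-Thiocarbonyldiimidazole would give the C11 imidazolylthiocarbonyl ester F10. Barton–McCombie reduction (Bu3SnH, AIBN, high hydride concentration to outrun transannular addition) would give the 11-deoxy 13-acetate F11. K2CO3/MeOH would remove the acetate and give 27.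

**Further compounds**

F1 | step 16 | (4S,5R)-5-(hydroxymethyl)-4-{[(2R,3R)-3-methyl-3-(prop-2-en-1-yl)oxiran-2-yl]methyl}oxolan-2-one | O=C1C[C@H](C[C@H]3O[C@]3(C)CC=C)[C@H](CO)O1
F2 | step 16 | (2R,3S)-3-{[(2R,3R)-3-methyl-3-(prop-2-en-1-yl)oxiran-2-yl]methyl}-5-oxooxolane-2-carbaldehyde | O=C1C[C@H](C[C@H]3O[C@]3(C)CC=C)[C@H](C=O)O1
F3 | step 16 | (6S)-2-bromo-6-methyl-6-(triethylsilyloxy)oct-7-en-3-one | C=C[C@@](C)(O[Si](CC)(CC)CC)CCC(=O)C(C)Br
F4 | step 16 | open-chain aldol diene (C12–C13 formed, C6 and C7 as terminal vinyl groups) | O=C1C[C@H](C[C@H]3O[C@]3(C)CC=C)[C@H]([C@H](O)[C@@H](C)C(=O)CC[C@](C)(O[Si](CC)(CC)CC)C=C)O1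
F5 | step 13 | (S)-4-methylhex-5-ene-1,4-diol | C=C[C@@](C)(O)CCCO
F6 | step 13 | cross-metathesis diol (free C8 and C11 hydroxyls, PMB ether at C13) | O=C1C[C@H](C[C@H]3O[C@]3(C)C/C=C/[C@@](C)(O)CCCO)[C@H](COCc2ccc(OC)cc2)O1
F7 | step 13 | bis(triethylsilyl) ether of F6 | O=C1C[C@H](C[C@H]3O[C@]3(C)C/C=C/[C@@](C)(O[Si](CC)(CC)CC)CCCO[Si](CC)(CC)CC)[C@H](COCc2ccc(OC)cc2)O1
F8 | step 13 | C11 aldehyde (8-OTES, PMB ether at C13) | O=C1C[C@H](C[C@H]3O[C@]3(C)C/C=C/[C@@](C)(O[Si](CC)(CC)CC)CCC=O)[C@H](COCc2ccc(OC)cc2)O1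
F9 | step 18 | 11-hydroxy 13-acetate macrocycle (11,13-anti) | C1C(=O)O[C@H]2[C@H](OC(C)=O)[C@@H](C)[C@@H](O)CC[C@](C)(O[Si](CC)(CC)CC)/C=C/C[C@@]3(C)O[C@@H]3C[C@@H]12
F10 | step 18 | C11 O-(imidazol-1-ylthiocarbonyl) derivative of F9 | C1C(=O)O[C@H]2[C@H](OC(C)=O)[C@@H](C)[C@@H](OC(=S)n4ccnc4)CC[C@](C)(O[Si](CC)(CC)CC)/C=C/C[C@@]3(C)O[C@@H]3C[C@@H]12
F11 | step 18 | 11-deoxy 13-acetate macrocycle (saturated lactone α-carbon) | C1C(=O)O[C@H]2[C@H](OC(C)=O)[C@@H](C)CCC[C@](C)(O[Si](CC)(CC)CC)/C=C/C[C@@]3(C)O[C@@H]3C[C@@H]12
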